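Numbering used: pyran O1, C2 (CH3), C3 (CH2OH; carbinol carbon = C7), C4 (arm CH2 = Cα), C5 (CO2Me), C6.
Retrosynthetic cuts, in order: C7 oxidation level (CH2OH from CHO from CONMe2); ring bond C3–C4 (intramolecular 1,4-addition); enol ether bond O1–C6; ester C–O of the hydroxytyrosol arm.
Enabling feature: C4 is β to the arm carbonyl and C3 is α to C7, and O1–C6H=C5(CO2Me)–C4H=Cα–CO2 is ring-opened methyl coumalate, so the acceptor half comes from cleaving the C6–O bond of that 2-pyranone.
Forward order: amide from (S)-3-hydroxybutanoate; alkoxide 1,6-addition/ring opening of methyl coumalate; Mitsunobu ester; closure of the dihydropyran (the only ring built) at C3–C4; CONMe2 to CHO to CH2OH; desilylation.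
Stereochemistry: C2 from ethyl (S)-3-hydroxybutanoate; C4 by 1,3-induction from C2 in the ring closure; C3 by equilibration of the C3 aldehyde to the 2,3-cis/3,4-trans (trans-diaxial) arrangement.
Key step: step 4

Remark: the C2=C3 geometry of dienoates 5 and 7 (Z as formed) may drift toward E without consequence, because that carbon ends as the CH2 of the ester arm.

Step 1
Reactants: 1 ethyl (3S)-3-hydroxybutanoate
Product: 2 (3S)-3-hydroxy-N,N-dimethylbutanamide
Conditions: Me2NH (33% in EtOH, excess), sealed tube, 60 °C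
Reagents that add atoms: dimethylamine, CNC
Why: Aminolysis of the β-hydroxy ester installs the tertiary amide that later activates C3 as the only enolisable position and is the only group the hydrozirconation reduces; the stereocenter (future C2) is not touched.

Step 2
Reactants: 2 (3S)-3-hydroxy-N,N-dimethylbutanamide; 3 methyl coumalate (methyl 2-oxo-2H-pyran-5-carboxylate)
Product: 5 (2Z,4E)-5-{[(2S)-4-(dimethylamino)-4-oxobutan-2-yl]oxy}-4-(methoxycarbonyl)penta-2,4-dienoic acid, via sodium 6-alkoxy-6H-pyran-2-olate 4 (not isolated)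
Conditions: 2, NaN(SiMe3)2 (1.0 equiv), THF, −78 °C; then 3, −78 → 0 °C; cold 1 M HCl to pH 3
Reagents that add atoms: none
Why: The sodium alkoxide of 2 should add to C6 of the 2-pyranone (conjugate 1,6-addition at the carbon activated by both carbonyls) and adduct 4 should open by β-elimination of the ring carboxylate (nucleophilic ring opening of a 2-pyranone), which forms O1–C6 with the ether oxygen cis to the vinyl arm as the later ring requires; no stereocenter is created.

Step 3
Reactants: 5 (2Z,4E)-5-{[(2S)-4-(dimethylamino)-4-oxobutan-2-yl]oxy}-4-(methoxycarbonyl)penta-2,4-dienoic acid; 6 hydroxytyrosol (2-(3,4-dihydroxyphenyl)ethanol)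
Product: 7 2-(3,4-dihydroxyphenyl)ethyl (2Z,4E)-5-{[(2S)-4-(dimethylamino)-4-oxobutan-2-yl]oxy}-4-(methoxycarbonyl)penta-2,4-dienoate
Conditions: PPh3, DIAD, THF, 0 °C → rt
Reagents that add atoms: none
Why: Mitsunobu esterification activates only the primary aliphatic hydroxyl of 6 and uses the carboxylate, far more acidic than the phenols, as nucleophile, so the catechol needs no protection and the dienoyl group is never activated as an acyl donor.

Step 4
Reactants: 7 2-(3,4-dihydroxyphenyl)ethyl (2Z,4E)-5-{[(2S)-4-(dimethylamino)-4-oxobutan-2-yl]oxy}-4-(methoxycarbonyl)penta-2,4-dienoate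
Product: 10 methyl (2S,4S)-4-(2-{2-[3,4-bis(tert-butyldimethylsilyloxy)phenyl]ethoxy}-2-oxoethyl)-3-(dimethylcarbamoyl)-2-methyl-3,4-dihydro-2H-pyran-5-carboxylate as a pair of C3 epimers, via silyl ketene N,O-acetal 8 (not isolated), via cyclized silyl ketene acetal 9 (not isolated)
Conditions: TBSOTf (4.5 equiv), Et3N (6 equiv), CH2Cl2, −78 → 0 °C; then aq. NaHCO3, brief 0.5 M HCl/THF
Reagents that add atoms: tert-butyldimethylsilyl trifluoromethanesulfonate, CC(C)(C)[Si](C)(C)OS(=O)(=O)C(F)(F)F
Why: TBSOTf/Et3N caps both phenols, O-silylates the amide (C3H2 is the only sp3 α-position in 7) and deprotonates C3 to the Z silyl ketene N,O-acetal 8; silyl activation of the dienoate carbonyl then lets C3 add to C4, the β-carbon of the arm ester, giving the ester silyl ketene acetal 9, which is hydrolysed on work-up. The closest known reaction type is the silyl triflate/amine-mediated intramolecular Mukaiyama–Michael addition of an in situ silyl enol ether to a tethered α,β-unsaturated ester. The dihydropyran is the only ring closed, in a 6-(enolexo)-exo-trig mode at C3–C4, with the C5=C6 vinylogous carbonate carried in the tether. C4 is set by 1,3-induction from C2: for orbital overlap the attacked C4=Cα bond must stand perpendicular to the O1–C6=C5 plane, so the arm becomes pseudoaxial (which also relieves allylic strain with the C5 ester), and the C2 methyl takes the equatorial site of the half-chair to avoid a syn-diaxial contact with it, which gives the 2,4-trans relationship; C3 forms without reliable bias and is fixed in step 5. The step needs addition at C4 rather than C6 (the other electrophilic terminus of the push-pull diene) and survival of the C2–O1 bond: ring size secures the first (attack at C6 would close an oxetane), and neutral silyl species at low temperature instead of a metal enolate should disfavour β-elimination of the vinylogous carboxylate.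

Step 5
Reactants: 10 methyl (2S,4S)-4-(2-{2-[3,4-bis(tert-butyldimethylsilyloxy)phenyl]ethoxy}-2-oxoethyl)-3-(dimethylcarbamoyl)-2-methyl-3,4-dihydro-2H-pyran-5-carboxylate
Product: 11 methyl (2S,3S,4S)-4-(2-{2-[3,4-bis(tert-butyldimethylsilyloxy)phenyl]ethoxy}-2-oxoethyl)-3-formyl-2-methyl-3,4-dihydro-2H-pyran-5-carboxylate
Conditions: Cp2Zr(H)Cl (1.5 equiv), THF, rt, 20 min; H2O, SiO2 filtration; then Et3N (0.2 equiv), CH2Cl2, rt
Reagents that add atoms: none
Why: Hydrozirconation of the tertiary amide carbonyl gives a zirconated hemiaminal that releases the aldehyde on work-up while the esters and the vinylogous carbonate stay inert, and Et3N then equilibrates C3 by enolisation to the thermodynamically preferred 2,3-cis/3,4-trans arrangement (formyl axial and anti to the axial arm, methyl equatorial), which sets C3.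

Step 6
Reactants: 11 methyl (2S,3S,4S)-4-(2-{2-[3,4-bis(tert-butyldimethylsilyloxy)phenyl]ethoxy}-2-oxoethyl)-3-formyl-2-methyl-3,4-dihydro-2H-pyran-5-carboxylate
Product: 12 methyl (2S,3R,4S)-4-(2-{2-[3,4-bis(tert-butyldimethylsilyloxy)phenyl]ethoxy}-2-oxoethyl)-3-(hydroxymethyl)-2-methyl-3,4-dihydro-2H-pyran-5-carboxylate
Conditions: NaBH4, MeOH/THF, −40 °C; AcOH quench at −40 °C
Reagents that add atoms: none
Why: Borohydride reduction of the aldehyde at low temperature is much faster than attack on either ester and creates no stereocenter, and the cold acidic quench keeps the new alkoxide from lactonising onto the arm ester.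

Step 7
Reactants: 12 methyl (2S,3R,4S)-4-(2-{2-[3,4-bis(tert-butyldimethylsilyloxy)phenyl]ethoxy}-2-oxoethyl)-3-(hydroxymethyl)-2-methyl-3,4-dihydro-2H-pyran-5-carboxylate
Product: 13 methyl (2S,3R,4S)-4-{2-[2-(3,4-dihydroxyphenyl)ethoxy]-2-oxoethyl}-3-(hydroxymethyl)-2-methyl-3,4-dihydro-2H-pyran-5-carboxylate (target)
Conditions: KHF2 (4 equiv), MeOH, rt
Reagents that add atoms: none
Why: Bifluoride cleaves aryl silyl ethers selectively under nearly neutral conditions (fluoride desilylation of phenolic silyl ethers), so the primary alcohol, the arm ester, the vinylogous carbonate and the three stereocenters should be left untouched.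

Compound list
1 | ethyl (3S)-3-hydroxybutanoate | CCOC(=O)C[C@H](C)O | starting material
2 | (3S)-3-hydroxy-N,N-dimethylbutanamide | CN(C)C(=O)C[C@H](C)O | intermediate
3 | methyl coumalate (methyl 2-oxo-2H-pyran-5-carboxylate) | COC(=O)C1=COC(=O)C=C1 | starting material
4 | sodium 6-{[(2S)-4-(dimethylamino)-4-oxobutan-2-yl]oxy}-5-(methoxycarbonyl)-6H-pyran-2-olate (C6 of the pyran not defined) | COC(=O)C1=CC=C([O-])OC1O[C@@H](C)CC(=O)N(C)C.[Na+] | intermediate
5 | (2Z,4E)-5-{[(2S)-4-(dimethylamino)-4-oxobutan-2-yl]oxy}-4-(methoxycarbonyl)penta-2,4-dienoic acid | CN(C)C(=O)C[C@H](C)O/C=C(C(=O)OC)\C=C/C(=O)O | intermediate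
6 | hydroxytyrosol, 2-(3,4-dihydroxyphenyl)ethanol | OCCc1ccc(O)c(O)c1 | starting material
7 | 2-(3,4-dihydroxyphenyl)ethyl (2Z,4E)-5-{[(2S)-4-(dimethylamino)-4-oxobutan-2-yl]oxy}-4-(methoxycarbonyl)penta-2,4-dienoate | CN(C)C(=O)C[C@H](C)O/C=C(C(=O)OC)\C=C/C(=O)OCCc1ccc(O)c(O)c1 | intermediate
8 | 2-[3,4-bis(tert-butyldimethylsilyloxy)phenyl]ethyl (2Z,4E)-5-{[(2S,3Z)-4-(tert-butyldimethylsilyloxy)-4-(dimethylamino)but-3-en-2-yl]oxy}-4-(methoxycarbonyl)penta-2,4-dienoate | C[C@H](O/C=C(C(=O)OC)\C=C/C(=O)OCCc1ccc(O[Si](C)(C)C(C)(C)C)c(O[Si](C)(C)C(C)(C)C)c1)/C=C(\O[Si](C)(C)C(C)(C)C)N(C)C | intermediate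
9 | methyl (2S,4S)-4-[2-{2-[3,4-bis(tert-butyldimethylsilyloxy)phenyl]ethoxy}-2-(tert-butyldimethylsilyloxy)ethenyl]-3-(dimethylcarbamoyl)-2-methyl-3,4-dihydro-2H-pyran-5-carboxylate (C3 and the ketene acetal geometry not defined) | COC(=O)C1=CO[C@@H](C)C(C(=O)N(C)C)[C@@H]1C=C(O[Si](C)(C)C(C)(C)C)OCCc1ccc(O[Si](C)(C)C(C)(C)C)c(O[Si](C)(C)C(C)(C)C)c1 | intermediate
10 | methyl (2S,4S)-4-(2-{2-[3,4-bis(tert-butyldimethylsilyloxy)phenyl]ethoxy}-2-oxoethyl)-3-(dimethylcarbamoyl)-2-methyl-3,4-dihydro-2H-pyran-5-carboxylate (C3 not defined) | COC(=O)C1=CO[C@@H](C)C(C(=O)N(C)C)[C@@H]1CC(=O)OCCc1ccc(O[Si](C)(C)C(C)(C)C)c(O[Si](C)(C)C(C)(C)C)c1 | intermediate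
11 | methyl (2S,3S,4S)-4-(2-{2-[3,4-bis(tert-butyldimethylsilyloxy)phenyl]ethoxy}-2-oxoethyl)-3-formyl-2-methyl-3,4-dihydro-2H-pyran-5-carboxylate | COC(=O)C1=CO[C@@H](C)[C@@H](C=O)[C@@H]1CC(=O)OCCc1ccc(O[Si](C)(C)C(C)(C)C)c(O[Si](C)(C)C(C)(C)C)c1 | intermediate
12 | methyl (2S,3R,4S)-4-(2-{2-[3,4-bis(tert-butyldimethylsilyloxy)phenyl]ethoxy}-2-oxoethyl)-3-(hydroxymethyl)-2-methyl-3,4-dihydro-2H-pyran-5-carboxylate | COC(=O)C1=CO[C@@H](C)[C@@H](CO)[C@@H]1CC(=O)OCCc1ccc(O[Si](C)(C)C(C)(C)C)c(O[Si](C)(C)C(C)(C)C)c1 | intermediate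
13 | methyl (2S,3R,4S)-4-{2-[2-(3,4-dihydroxyphenyl)ethoxy]-2-oxoethyl}-3-(hydroxymethyl)-2-methyl-3,4-dihydro-2H-pyran-5-carboxylate | COC(=O)C1=CO[C@@H](C)[C@@H](CO)[C@@H]1CC(=O)OCCc1ccc(O)c(O)c1 | target

Total step count: 7. Longest linear sequence: 7 steps (1 → 2 → 5 → 7 → 10 → 11 → 12 → 13).

Steps most likely to fail

Step 4. The ring-oxygen lone pair deactivates the dienoate, so the 1,4-addition may stall; during a long reaction the silylated vinylogous carbonate may then be lost by β-elimination across C3–C2–O1. Fallback: use a pre-formed lithium amide enolate, which is far more nucleophilic and should cyclise within minutes at −78 °C. It sets out from 7: silylation of both phenols (TBSCl, imidazole, DMF) gives 2-[3,4-bis(tert-butyldimethylsilyloxy)phenyl]ethyl (2Z,4E)-5-{[(2S)-4-(dimethylamino)-4-oxobutan-2-yl]oxy}-4-(methoxycarbonyl)penta-2,4-dienoate F1. Treatment with LiN(iPr)2 in THF at −78 °C and a cold AcOH quench should close the ring by anionic 6-exo-trig Michael addition and give 10, where the route is rejoined.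

Step 2. The alkoxide may attack the lactone carbonyl (acyl transfer) instead of C6, the pyranone may oligomerise under base, or the Z-dienoic acid may re-close to 3 with loss of 2 on acidification. Fallback: attach the chiral alcohol by acid-catalysed alkoxy exchange instead of alkoxide addition. It sets out from 3: NaOMe in MeOH opens the ring to (2Z,4E)-5-methoxy-4-(methoxycarbonyl)penta-2,4-dienoic acid F2. Mitsunobu coupling with 6 (PPh3, DIAD) gives 2-(3,4-dihydroxyphenyl)ethyl (2Z,4E)-5-methoxy-4-(methoxycarbonyl)penta-2,4-dienoate F3. Heating F3 with 2 and pyridinium p-toluenesulfonate in toluene, with removal of methanol, exchanges the enol ether by addition–elimination at C6 and gives 7, where the route is rejoined.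

Step 5. Excess hydride may over-reduce the amide or touch an ester, and the amine equilibration may erode C2 through reversible β-elimination and oxa-Michael re-addition. Fallback: electrophilic amide activation instead of hydrometalation. It sets out from 10: Tf2O and 2-fluoropyridine (CH2Cl2, −78 → 0 °C) give the iminium triflate, Et3SiH delivers one hydride, and aqueous hydrolysis releases 11 (equilibrated at C3 as before), where the route is rejoined; this detour makes no new compound F0.

Further compounds
F1 | step 4 | 2-[3,4-bis(tert-butyldimethylsilyloxy)phenyl]ethyl (2Z,4E)-5-{[(2S)-4-(dimethylamino)-4-oxobutan-2-yl]oxy}-4-(methoxycarbonyl)penta-2,4-dienoate | CN(C)C(=O)C[C@H](C)O/C=C(C(=O)OC)\C=C/C(=O)OCCc1ccc(O[Si](C)(C)C(C)(C)C)c(O[Si](C)(C)C(C)(C)C)c1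
F2 | step 2 | (2Z,4E)-5-methoxy-4-(methoxycarbonyl)penta-2,4-dienoic acid | CO/C=C(C(=O)OC)\C=C/C(=O)O
F3 | step 2 | 2-(3,4-dihydroxyphenyl)ethyl (2Z,4E)-5-methoxy-4-(methoxycarbonyl)penta-2,4-dienoate | CO/C=C(C(=O)OC)\C=C/C(=O)OCCc1ccc(O)c(O)c1
F0 | step 5 | none | none
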